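**Plan**

1. Retrosynthesis: the two CH2OH groups of the butanediol come from a γ-lactone. The cuts are, in order: the bond between butanediol C2 and the benzylic CH2 on C5 of the dihydrobenzofuran (lactone enolate + benzylic bromide), then O1–C2 of the dihydrobenzofuran, then C2–C3 (auxiliary alkylation of an arylacetyl imide), then the aryl–CH2CO bond (Pd coupling).
2. Enabling feature: C2 of the dihydrobenzofuran is benzylic and para to the free OH of its guaiacyl ring, so it is the exocyclic carbon of a p-quinone methide. O1, the phenol oxygen on C7a of the central arene, stands 1,5 to C2, so its addition closes the five-membered ring.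
3. Forward order: arylacetic acid, C2–C3 by Evans alkylation, debenzylation, oxidative O1–C2 closure (the dihydrofuran ring), benzylic bromide, union with the (R)-lactone, hydride opening of the lactone to the 1,4-diol, desilylation.
4. Stereochemistry: C3 comes from (R)-4-benzyloxazolidin-2-one, and C2 follows from C3 in the trans-selective closure. Butanediol C3 comes from (S)-4-benzyloxazolidin-2-one (lactone C4), and butanediol C2 from alkylation of the lactone enolate anti to the C4 substituent.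

Key step: step 9

Remark: the carbon para to O1 is carried as a methyl ester, which deactivates the central phenol toward Ag2O as an aldehyde would but needs no masking in the enolate and borohydride steps; the primary alcohol is left free in the ring closure; compound 1 is assumed to be purchasable (otherwise one bromination of methyl vanillate).

**Route**

Step 1
Reactants: 1 methyl 3-bromo-4-hydroxy-5-methoxybenzoate
Product: 2 methyl 4-(benzyloxy)-3-bromo-5-methoxybenzoate
Conditions: BnBr, K2CO3, DMF, 60 °C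
Reagents that add atoms: benzyl bromide, BrCc1ccccc1
Why: Williamson ether synthesis on an acidic, ester-bearing phenol, giving a benzyl ether that should survive every step up to the hydrogenolysis in step 8.

Step 2
Reactants: 2 methyl 4-(benzyloxy)-3-bromo-5-methoxybenzoate
Product: 3 tert-butyl 2-[2-(benzyloxy)-3-methoxy-5-(methoxycarbonyl)phenyl]acetate
Conditions: BrZnCH2CO2t-Bu (1.5 equiv, commercial THF solution), Pd2(dba)3 (2 mol %), XPhos (5 mol %), THF, 65 °C
Reagents that add atoms: (2-tert-butoxy-2-oxoethyl)zinc bromide, CC(C)(C)OC(=O)C[Zn]Br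
Why: Palladium-catalysed α-arylation of a Reformatsky zinc enolate (Negishi-type cross-coupling), in which the neutral zinc enolate tolerates the methyl benzoate and a mono-ortho-substituted aryl bromide is a standard partner.

Step 3
Reactants: 3 tert-butyl 2-[2-(benzyloxy)-3-methoxy-5-(methoxycarbonyl)phenyl]acetate
Product: 4 2-[2-(benzyloxy)-3-methoxy-5-(methoxycarbonyl)phenyl]acetic acid
Conditions: TFA/CH2Cl2 (1:3), 0 °C to rt
Reagents that add atoms: none
Why: Acidolysis of the tert-butyl ester (E1 loss of isobutene) should leave the methyl ester and the aryl benzyl ether intact.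

Step 4
Reactants: 4 2-[2-(benzyloxy)-3-methoxy-5-(methoxycarbonyl)phenyl]acetic acid; 5 (R)-4-benzyl-1,3-oxazolidin-2-one
Product: 7 (4R)-4-benzyl-3-{2-[2-(benzyloxy)-3-methoxy-5-(methoxycarbonyl)phenyl]acetyl}-1,3-oxazolidin-2-one, via mixed pivalic anhydride 6 (not isolated)
Conditions: PivCl, Et3N, THF, −20 °C; then LiCl, 5, −20 °C to rt
Reagents that add atoms: none
Why: N-acylation of the oxazolidinone through a mixed pivalic anhydride under LiCl/Et3N activation, the nucleophile attacking the less hindered arylacetyl carbonyl.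

Step 5
Reactants: 8 [4-(benzyloxy)-3-methoxyphenyl]methanol
Product: 9 1-(benzyloxy)-4-(bromomethyl)-2-methoxybenzene
Conditions: PBr3, Et2O, 0 °C; used at once
Reagents that add atoms: phosphorus tribromide, BrP(Br)Br
Why: Bromide substitution of an electron-rich benzylic alcohol through its phosphite ester, a routine preparation of this type of benzylic bromide.

Step 6
Reactants: 7 (4R)-4-benzyl-3-{2-[2-(benzyloxy)-3-methoxy-5-(methoxycarbonyl)phenyl]acetyl}-1,3-oxazolidin-2-one; 9 1-(benzyloxy)-4-(bromomethyl)-2-methoxybenzene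
Product: 11 (4R)-4-benzyl-3-{(2R)-2-[2-(benzyloxy)-3-methoxy-5-(methoxycarbonyl)phenyl]-3-[4-(benzyloxy)-3-methoxyphenyl]propanoyl}-1,3-oxazolidin-2-one, via sodium Z-enolate 10 (not isolated)
Conditions: NaN(SiMe3)2, THF, −78 °C; then 9, −78 to −40 °C; AcOH quench at −78 °C
Reagents that add atoms: none
Why: Evans asymmetric alkylation in which the chelated sodium Z-enolate 10 is attacked by the benzylic bromide on the face opposite the C4 benzyl group of the (R)-auxiliary, setting the (2R) centre that becomes C3 of the dihydrobenzofuran, the construction used for 2,3-diarylpropanols in isoflavan synthesis.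

Step 7
Reactants: 11 (4R)-4-benzyl-3-{(2R)-2-[2-(benzyloxy)-3-methoxy-5-(methoxycarbonyl)phenyl]-3-[4-(benzyloxy)-3-methoxyphenyl]propanoyl}-1,3-oxazolidin-2-one
Product: 12 methyl 4-(benzyloxy)-3-{(2R)-1-[4-(benzyloxy)-3-methoxyphenyl]-3-hydroxypropan-2-yl}-5-methoxybenzoate
Conditions: NaBH4, THF/H2O (4:1), 0 °C to rt
Reagents that add atoms: none
Why: Reductive removal of the auxiliary by borohydride attack on the exocyclic imide carbonyl, under conditions that should neither reduce the methyl benzoate nor epimerise the α-aryl centre.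

Step 8
Reactants: 12 methyl 4-(benzyloxy)-3-{(2R)-1-[4-(benzyloxy)-3-methoxyphenyl]-3-hydroxypropan-2-yl}-5-methoxybenzoate
Product: 13 methyl 4-hydroxy-3-[(2R)-1-hydroxy-3-(4-hydroxy-3-methoxyphenyl)propan-2-yl]-5-methoxybenzoate
Conditions: H2 (1 atm), Pd/C (10 %), EtOAc/MeOH, rt
Reagents that add atoms: none
Why: Hydrogenolysis of both aryl benzyl ethers, with nothing else in 12 that is reducible under these conditions.

Step 9
Reactants: 13 methyl 4-hydroxy-3-[(2R)-1-hydroxy-3-(4-hydroxy-3-methoxyphenyl)propan-2-yl]-5-methoxybenzoate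
Product: 15 methyl (2S,3R)-2-(4-hydroxy-3-methoxyphenyl)-3-(hydroxymethyl)-7-methoxy-2,3-dihydro-1-benzofuran-5-carboxylate, via p-quinone methide 14 (not isolated)
Conditions: Ag2O (1.1 equiv), CH2Cl2/acetone (4:1), rt, dark
Reagents that add atoms: none
Why: Ag2O takes two electrons and two protons (the phenolic hydrogen and one benzylic hydrogen) from the 4-alkyl-2-methoxyphenol of 13 to give p-quinone methide 14, and the phenol oxygen of the benzoate ring then adds to the exocyclic methide carbon, which forms O1–C2 and restores the aromatic guaiacyl ring. The closest known reaction type is the oxidation of 4-alkylguaiacols to p-quinone methides by Ag2O or a quinone with intramolecular capture by an oxygen nucleophile, the same event that closes the phenylcoumaran ring in oxidative 8–5 coupling of coniferyl-type phenols. The dihydrofuran ring closes in the 5-exo-trig mode, the methide C=C lying outside the new ring. C2 is controlled by the existing C3 centre: the phenol adds to the methide face that puts the guaiacyl group anti to the C3 hydroxymethyl group, and because the addition can reverse through 14 the trans (2S,3R) isomer is also the one that accumulates. The step needs oxidation of only one of the two phenols, which the para methoxycarbonyl group secures by raising the oxidation potential of the central phenol and leaving it no para benzylic hydrogen while keeping it acidic enough to react as the phenoxide; the primary alcohol could only close an oxetane and should not compete. Use of about one equivalent of Ag2O should keep 15 from being dehydrogenated further to the benzofuran.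

Step 10
Reactants: 15 methyl (2S,3R)-2-(4-hydroxy-3-methoxyphenyl)-3-(hydroxymethyl)-7-methoxy-2,3-dihydro-1-benzofuran-5-carboxylate
Product: 16 methyl (2S,3R)-7-methoxy-2-{3-methoxy-4-[(triisopropylsilyl)oxy]phenyl}-3-{[(triisopropylsilyl)oxy]methyl}-2,3-dihydro-1-benzofuran-5-carboxylate
Conditions: TIPSCl (2.6 equiv), imidazole, DMAP (cat.), DMF, rt
Reagents that add atoms: triisopropylsilyl chloride, CC(C)[Si](Cl)(C(C)C)C(C)C
Why: Silyl ether formation on the phenol and the primary alcohol in one operation, which also removes the free phenol that could reopen the ring through the quinone methide in the basic steps that follow.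

Step 11
Reactants: 16 methyl (2S,3R)-7-methoxy-2-{3-methoxy-4-[(triisopropylsilyl)oxy]phenyl}-3-{[(triisopropylsilyl)oxy]methyl}-2,3-dihydro-1-benzofuran-5-carboxylate
Product: 17 [(2S,3R)-7-methoxy-2-{3-methoxy-4-[(triisopropylsilyl)oxy]phenyl}-3-{[(triisopropylsilyl)oxy]methyl}-2,3-dihydro-1-benzofuran-5-yl]methanol
Conditions: i-Bu2AlH (2.5 equiv), CH2Cl2, −78 to 0 °C; aqueous potassium sodium tartrate
Reagents that add atoms: none
Why: Hydride reduction of the aryl methyl ester to the benzylic alcohol, to which the silyl ethers and the cyclic benzylic ether are inert at low temperature.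

Step 12
Reactants: 17 [(2S,3R)-7-methoxy-2-{3-methoxy-4-[(triisopropylsilyl)oxy]phenyl}-3-{[(triisopropylsilyl)oxy]methyl}-2,3-dihydro-1-benzofuran-5-yl]methanol
Product: 18 (2S,3R)-5-(bromomethyl)-7-methoxy-2-{3-methoxy-4-[(triisopropylsilyl)oxy]phenyl}-3-{[(triisopropylsilyl)oxy]methyl}-2,3-dihydro-1-benzofuran
Conditions: CBr4, PPh3, CH2Cl2, 0 °C; used at once
Reagents that add atoms: carbon tetrabromide, BrC(Br)(Br)Br
Why: Appel reaction, whose neutral conditions should convert the benzylic alcohol to the bromide without ionising the O1–C2 bond or touching the silyl ethers.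

Step 13
Reactants: 19 3-(4-hydroxy-3-methoxyphenyl)propanoic acid
Product: 21 3-{3-methoxy-4-[(triisopropylsilyl)oxy]phenyl}propanoic acid, via bis-silylated ester 20 (not isolated)
Conditions: TIPSCl (2.4 equiv), imidazole, DMF, rt; then K2CO3, MeOH/THF/H2O, rt; 1 M HCl to pH 3
Reagents that add atoms: triisopropylsilyl chloride, CC(C)[Si](Cl)(C(C)C)C(C)C
Why: Silylation of phenol and acid followed by selective hydrolysis of the labile silyl ester, the aryl silyl ether being stable to mild carbonate.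

Step 14
Reactants: 21 3-{3-methoxy-4-[(triisopropylsilyl)oxy]phenyl}propanoic acid; 22 (S)-4-benzyl-1,3-oxazolidin-2-one
Product: 24 (4S)-4-benzyl-3-(3-{3-methoxy-4-[(triisopropylsilyl)oxy]phenyl}propanoyl)-1,3-oxazolidin-2-one, via mixed pivalic anhydride 23 (not isolated)
Conditions: PivCl, Et3N, THF, −20 °C; then LiCl, 22, −20 °C to rt
Reagents that add atoms: none
Why: N-acylation of the oxazolidinone through the mixed pivalic anhydride, as in step 4.

Step 15
Reactants: 24 (4S)-4-benzyl-3-(3-{3-methoxy-4-[(triisopropylsilyl)oxy]phenyl}propanoyl)-1,3-oxazolidin-2-one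
Product: 26 tert-butyl (3R)-4-[(4S)-4-benzyl-2-oxo-1,3-oxazolidin-3-yl]-3-({3-methoxy-4-[(triisopropylsilyl)oxy]phenyl}methyl)-4-oxobutanoate, via sodium Z-enolate 25 (not isolated)
Conditions: NaN(SiMe3)2, THF, −78 °C; then BrCH2CO2t-Bu, −78 to −40 °C
Reagents that add atoms: tert-butyl bromoacetate, CC(C)(C)OC(=O)CBr
Why: Evans asymmetric alkylation in which the bromoacetate attacks the chelated sodium Z-enolate anti to the benzyl group of the (S)-auxiliary, setting the (R) centre that becomes C4 of the lactone.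

Step 16
Reactants: 26 tert-butyl (3R)-4-[(4S)-4-benzyl-2-oxo-1,3-oxazolidin-3-yl]-3-({3-methoxy-4-[(triisopropylsilyl)oxy]phenyl}methyl)-4-oxobutanoate
Product: 27 tert-butyl (3R)-4-hydroxy-3-({3-methoxy-4-[(triisopropylsilyl)oxy]phenyl}methyl)butanoate
Conditions: NaBH4, THF/H2O (4:1), 0 °C to rt
Reagents that add atoms: none
Why: Reductive cleavage of the imide by borohydride, which does not reduce the tert-butyl ester.

Step 17
Reactants: 27 tert-butyl (3R)-4-hydroxy-3-({3-methoxy-4-[(triisopropylsilyl)oxy]phenyl}methyl)butanoate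
Product: 28 (4R)-4-({3-methoxy-4-[(triisopropylsilyl)oxy]phenyl}methyl)oxolan-2-one
Conditions: TFA/CH2Cl2 (1:4), 0 °C to rt
Reagents that add atoms: none
Why: Acid-promoted lactonisation (loss of isobutene and closure of the γ-hydroxy acid to the five-membered lactone), which leaves the stereocentre and the acid-stable aryl silyl ether untouched.

Step 18
Reactants: 28 (4R)-4-({3-methoxy-4-[(triisopropylsilyl)oxy]phenyl}methyl)oxolan-2-one; 18 (2S,3R)-5-(bromomethyl)-7-methoxy-2-{3-methoxy-4-[(triisopropylsilyl)oxy]phenyl}-3-{[(triisopropylsilyl)oxy]methyl}-2,3-dihydro-1-benzofuran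
Product: 30 (3R,4R)-3-{[(2S,3R)-7-methoxy-2-{3-methoxy-4-[(triisopropylsilyl)oxy]phenyl}-3-{[(triisopropylsilyl)oxy]methyl}-2,3-dihydro-1-benzofuran-5-yl]methyl}-4-({3-methoxy-4-[(triisopropylsilyl)oxy]phenyl}methyl)oxolan-2-one, via lithium lactone enolate 29 (not isolated)
Conditions: LiN(SiMe3)2, THF, −78 °C; then DMPU, 18, −78 to −30 °C
Reagents that add atoms: none
Why: Alkylation of a β-substituted γ-butyrolactone enolate, in which the bromide enters anti to the C4 benzyl group and gives the trans (3R,4R) lactone, as in dibenzylbutyrolactone lignan syntheses.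

Step 19
Reactants: 30 the trans (3R,4R) lactone of step 18
Product: 31 (2R,3R)-2-{[(2S,3R)-7-methoxy-2-{3-methoxy-4-[(triisopropylsilyl)oxy]phenyl}-3-{[(triisopropylsilyl)oxy]methyl}-2,3-dihydro-1-benzofuran-5-yl]methyl}-3-({3-methoxy-4-[(triisopropylsilyl)oxy]phenyl}methyl)butane-1,4-diol
Conditions: LiAlH4, THF, 0 °C
Reagents that add atoms: none
Why: Hydride reduction of the lactone to the 1,4-diol, which affects no stereocentre and which triisopropylsilyl ethers should withstand at 0 °C.

Step 20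
Reactants: 31 the tris-silylated (2R,3R) diol of step 19
Product: 32 (2R,3R)-2-{[(2S,3R)-2-(4-hydroxy-3-methoxyphenyl)-3-(hydroxymethyl)-7-methoxy-2,3-dihydro-1-benzofuran-5-yl]methyl}-3-[(4-hydroxy-3-methoxyphenyl)methyl]butane-1,4-diol
Conditions: n-Bu4NF (4.5 equiv), AcOH (4.5 equiv), THF, 0 °C to rt
Reagents that add atoms: none
Why: Fluoride-induced cleavage of the three silyl ethers, buffered with acetic acid so that the liberated p-hydroxybenzyl ether of the dihydrobenzofuran is not opened through a quinone methide.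

**Compound list**

1 | methyl 3-bromo-4-hydroxy-5-methoxybenzoate | COC(=O)c1cc(Br)c(O)c(OC)c1 | starting material
2 | methyl 4-(benzyloxy)-3-bromo-5-methoxybenzoate | COC(=O)c1cc(Br)c(OCc2ccccc2)c(OC)c1 | intermediate
3 | tert-butyl 2-[2-(benzyloxy)-3-methoxy-5-(methoxycarbonyl)phenyl]acetate | COC(=O)c1cc(CC(=O)OC(C)(C)C)c(OCc2ccccc2)c(OC)c1 | intermediate
4 | 2-[2-(benzyloxy)-3-methoxy-5-(methoxycarbonyl)phenyl]acetic acid | COC(=O)c1cc(CC(=O)O)c(OCc2ccccc2)c(OC)c1 | intermediate
5 | (R)-4-benzyl-1,3-oxazolidin-2-one | O=C1N[C@H](Cc2ccccc2)CO1 | starting material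
6 | mixed anhydride of acid 4 with pivalic acid (formed in the flask) | COC(=O)c1cc(CC(=O)OC(=O)C(C)(C)C)c(OCc2ccccc2)c(OC)c1 | intermediate
7 | (4R)-4-benzyl-3-{2-[2-(benzyloxy)-3-methoxy-5-(methoxycarbonyl)phenyl]acetyl}-1,3-oxazolidin-2-one | COC(=O)c1cc(CC(=O)N2[C@H](Cc3ccccc3)COC2=O)c(OCc2ccccc2)c(OC)c1 | intermediate
8 | [4-(benzyloxy)-3-methoxyphenyl]methanol | COc1cc(CO)ccc1OCc1ccccc1 | starting material
9 | 1-(benzyloxy)-4-(bromomethyl)-2-methoxybenzene | COc1cc(CBr)ccc1OCc1ccccc1 | intermediate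
10 | sodium Z-enolate of imide 7 (formed in the flask) | [Na+].[O-]/C(=C\c1cc(C(=O)OC)cc(OC)c1OCc1ccccc1)N1[C@H](Cc2ccccc2)COC1=O | intermediate
11 | (4R)-4-benzyl-3-{(2R)-2-[2-(benzyloxy)-3-methoxy-5-(methoxycarbonyl)phenyl]-3-[4-(benzyloxy)-3-methoxyphenyl]propanoyl}-1,3-oxazolidin-2-one | COC(=O)c1cc(OC)c(OCc2ccccc2)c(c1)[C@H](C(=O)N1[C@H](Cc2ccccc2)COC1=O)Cc1ccc(OCc2ccccc2)c(OC)c1 | intermediate
12 | methyl 4-(benzyloxy)-3-{(2R)-1-[4-(benzyloxy)-3-methoxyphenyl]-3-hydroxypropan-2-yl}-5-methoxybenzoate | COC(=O)c1cc(OC)c(OCc2ccccc2)c(c1)[C@H](CO)Cc1ccc(OCc2ccccc2)c(OC)c1 | intermediate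
13 | methyl 4-hydroxy-3-[(2R)-1-hydroxy-3-(4-hydroxy-3-methoxyphenyl)propan-2-yl]-5-methoxybenzoate | COC(=O)c1cc(OC)c(O)c(c1)[C@H](CO)Cc1ccc(O)c(OC)c1 | intermediate
14 | methyl 4-hydroxy-3-[(2R)-1-hydroxy-3-(3-methoxy-4-oxocyclohexa-2,5-dien-1-ylidene)propan-2-yl]-5-methoxybenzoate (p-quinone methide, formed in the flask) | COC(=O)c1cc(OC)c(O)c(c1)[C@H](CO)C=C1C=CC(=O)C(OC)=C1 | intermediate
15 | methyl (2S,3R)-2-(4-hydroxy-3-methoxyphenyl)-3-(hydroxymethyl)-7-methoxy-2,3-dihydro-1-benzofuran-5-carboxylate | COC(=O)c1cc(OC)c2c(c1)[C@H](CO)[C@@H](c1ccc(O)c(OC)c1)O2 | intermediate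
16 | methyl (2S,3R)-7-methoxy-2-{3-methoxy-4-[(triisopropylsilyl)oxy]phenyl}-3-{[(triisopropylsilyl)oxy]methyl}-2,3-dihydro-1-benzofuran-5-carboxylate | COC(=O)c1cc(OC)c2c(c1)[C@H](CO[Si](C(C)C)(C(C)C)C(C)C)[C@@H](c1ccc(O[Si](C(C)C)(C(C)C)C(C)C)c(OC)c1)O2 | intermediate
17 | [(2S,3R)-7-methoxy-2-{3-methoxy-4-[(triisopropylsilyl)oxy]phenyl}-3-{[(triisopropylsilyl)oxy]methyl}-2,3-dihydro-1-benzofuran-5-yl]methanol | OCc1cc(OC)c2c(c1)[C@H](CO[Si](C(C)C)(C(C)C)C(C)C)[C@@H](c1ccc(O[Si](C(C)C)(C(C)C)C(C)C)c(OC)c1)O2 | intermediate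
18 | (2S,3R)-5-(bromomethyl)-7-methoxy-2-{3-methoxy-4-[(triisopropylsilyl)oxy]phenyl}-3-{[(triisopropylsilyl)oxy]methyl}-2,3-dihydro-1-benzofuran | BrCc1cc(OC)c2c(c1)[C@H](CO[Si](C(C)C)(C(C)C)C(C)C)[C@@H](c1ccc(O[Si](C(C)C)(C(C)C)C(C)C)c(OC)c1)O2 | intermediate
19 | 3-(4-hydroxy-3-methoxyphenyl)propanoic acid | COc1cc(CCC(=O)O)ccc1O | starting material
20 | triisopropylsilyl 3-{3-methoxy-4-[(triisopropylsilyl)oxy]phenyl}propanoate (formed in the flask) | COc1cc(CCC(=O)O[Si](C(C)C)(C(C)C)C(C)C)ccc1O[Si](C(C)C)(C(C)C)C(C)C | intermediate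
21 | 3-{3-methoxy-4-[(triisopropylsilyl)oxy]phenyl}propanoic acid | COc1cc(CCC(=O)O)ccc1O[Si](C(C)C)(C(C)C)C(C)C | intermediate
22 | (S)-4-benzyl-1,3-oxazolidin-2-one | O=C1N[C@@H](Cc2ccccc2)CO1 | starting material
23 | mixed anhydride of acid 21 with pivalic acid (formed in the flask) | COc1cc(CCC(=O)OC(=O)C(C)(C)C)ccc1O[Si](C(C)C)(C(C)C)C(C)C | intermediate
24 | (4S)-4-benzyl-3-(3-{3-methoxy-4-[(triisopropylsilyl)oxy]phenyl}propanoyl)-1,3-oxazolidin-2-one | COc1cc(CCC(=O)N2[C@@H](Cc3ccccc3)COC2=O)ccc1O[Si](C(C)C)(C(C)C)C(C)C | intermediate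
25 | sodium Z-enolate of imide 24 (formed in the flask) | [Na+].[O-]/C(=C\Cc1ccc(O[Si](C(C)C)(C(C)C)C(C)C)c(OC)c1)N1[C@@H](Cc2ccccc2)COC1=O | intermediate
26 | tert-butyl (3R)-4-[(4S)-4-benzyl-2-oxo-1,3-oxazolidin-3-yl]-3-({3-methoxy-4-[(triisopropylsilyl)oxy]phenyl}methyl)-4-oxobutanoate | COc1cc(C[C@H](CC(=O)OC(C)(C)C)C(=O)N2[C@@H](Cc3ccccc3)COC2=O)ccc1O[Si](C(C)C)(C(C)C)C(C)C | intermediate
27 | tert-butyl (3R)-4-hydroxy-3-({3-methoxy-4-[(triisopropylsilyl)oxy]phenyl}methyl)butanoate | COc1cc(C[C@H](CC(=O)OC(C)(C)C)CO)ccc1O[Si](C(C)C)(C(C)C)C(C)C | intermediate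
28 | (4R)-4-({3-methoxy-4-[(triisopropylsilyl)oxy]phenyl}methyl)oxolan-2-one | O=C1C[C@@H](Cc2ccc(O[Si](C(C)C)(C(C)C)C(C)C)c(OC)c2)CO1 | intermediate
29 | lithium enolate of lactone 28 (formed in the flask) | [Li+].[O-]C1=C[C@@H](Cc2ccc(O[Si](C(C)C)(C(C)C)C(C)C)c(OC)c2)CO1 | intermediate
30 | (3R,4R)-3-{[(2S,3R)-7-methoxy-2-{3-methoxy-4-[(triisopropylsilyl)oxy]phenyl}-3-{[(triisopropylsilyl)oxy]methyl}-2,3-dihydro-1-benzofuran-5-yl]methyl}-4-({3-methoxy-4-[(triisopropylsilyl)oxy]phenyl}methyl)oxolan-2-one | COc1cc(C[C@H]2COC(=O)[C@@H]2Cc2cc(OC)c3c(c2)[C@H](CO[Si](C(C)C)(C(C)C)C(C)C)[C@@H](c2ccc(O[Si](C(C)C)(C(C)C)C(C)C)c(OC)c2)O3)ccc1O[Si](C(C)C)(C(C)C)C(C)C | intermediate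
31 | (2R,3R)-2-{[(2S,3R)-7-methoxy-2-{3-methoxy-4-[(triisopropylsilyl)oxy]phenyl}-3-{[(triisopropylsilyl)oxy]methyl}-2,3-dihydro-1-benzofuran-5-yl]methyl}-3-({3-methoxy-4-[(triisopropylsilyl)oxy]phenyl}methyl)butane-1,4-diol | COc1cc(C[C@@H](CO)[C@H](CO)Cc2cc(OC)c3c(c2)[C@H](CO[Si](C(C)C)(C(C)C)C(C)C)[C@@H](c2ccc(O[Si](C(C)C)(C(C)C)C(C)C)c(OC)c2)O3)ccc1O[Si](C(C)C)(C(C)C)C(C)C | intermediate
32 | (2R,3R)-2-{[(2S,3R)-2-(4-hydroxy-3-methoxyphenyl)-3-(hydroxymethyl)-7-methoxy-2,3-dihydro-1-benzofuran-5-yl]methyl}-3-[(4-hydroxy-3-methoxyphenyl)methyl]butane-1,4-diol | COc1cc(C[C@@H](CO)[C@H](CO)Cc2cc(OC)c3c(c2)[C@H](CO)[C@@H](c2ccc(O)c(OC)c2)O3)ccc1O | target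

**Step count**

Total: 20 steps. Longest linear sequence: 14 steps (steps 1–4, 6–12 and 18–20, from compound 1).

**Steps most likely to fail**

Step 9. The quinone methide may lose the C3 hydrogen and tautomerise to the stilbene, or the ring-closed phenol may be oxidised further while Ag2O is still present, before clean closure is complete. The fallback separates oxidation from ring closure. It sets out from 13: DDQ (1 equiv) in CH2Cl2/MeOH at 0 °C should trap the methide with solvent and give the benzylic methyl ether methyl 4-hydroxy-3-[(2R)-1-hydroxy-3-(4-hydroxy-3-methoxyphenyl)-3-methoxypropan-2-yl]-5-methoxybenzoate F1 as both epimers at the new carbon. After removal of the oxidant, catalytic TsOH in CH2Cl2 should ionise the p-hydroxybenzyl ether with loss of methanol, and the neighbouring phenol closes the ring under equilibrating conditions to the trans isomer. The route is rejoined at 15.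

Step 18. The electron-rich benzylic bromide may ionise or alkylate itself before the enolate captures it, and proton exchange between enolate and product may cause double alkylation or incomplete conversion. The fallback replaces alkylation by aldol addition and deoxygenation. It sets out from 17, which is oxidised with MnO2 (CH2Cl2, rt) to (2S,3R)-7-methoxy-2-{3-methoxy-4-[(triisopropylsilyl)oxy]phenyl}-3-{[(triisopropylsilyl)oxy]methyl}-2,3-dihydro-1-benzofuran-5-carbaldehyde F2. Enolate 29, made from lactone 28 as in step 18, should add to F2 anti to the C4 substituent and give the trans aldol adduct (3S,4R)-3-{hydroxy[(2S,3R)-7-methoxy-2-{3-methoxy-4-[(triisopropylsilyl)oxy]phenyl}-3-{[(triisopropylsilyl)oxy]methyl}-2,3-dihydro-1-benzofuran-5-yl]methyl}-4-({3-methoxy-4-[(triisopropylsilyl)oxy]phenyl}methyl)oxolan-2-one F3 as a mixture of carbinol epimers (the ring carbons have the spatial arrangement of 30; the C3 label changes by the priority rules). Ionic hydrogenation (Et3SiH, BF3·OEt2, CH2Cl2, −78 to −40 °C) should remove the benzylic hydroxyl through the p-alkoxybenzyl cation, at a temperature low enough to leave the O1–C2 bond alone. The route is rejoined at 30.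

Step 6. Configurational purity may be lost by proton exchange at the acidic α-aryl centre, or the imide enolate may fragment to an arylketene on warming. The fallback alkylates without the auxiliary and then uses the auxiliary as a resolving handle. It sets out from 3 (with 9): LiN(i-Pr)2 in THF at −78 °C gives the lithium enolate of tert-butyl ester 3 F4, which is alkylated with 9 to racemic tert-butyl 2-[2-(benzyloxy)-3-methoxy-5-(methoxycarbonyl)phenyl]-3-[4-(benzyloxy)-3-methoxyphenyl]propanoate F5. TFA in CH2Cl2 gives racemic 2-[2-(benzyloxy)-3-methoxy-5-(methoxycarbonyl)phenyl]-3-[4-(benzyloxy)-3-methoxyphenyl]propanoic acid F6. Under the conditions of step 4 this is activated as its mixed pivalic anhydride F7 and acylates 5, giving 11 together with its (2S) epimer, (4R)-4-benzyl-3-{(2S)-2-[2-(benzyloxy)-3-methoxy-5-(methoxycarbonyl)phenyl]-3-[4-(benzyloxy)-3-methoxyphenyl]propanoyl}-1,3-oxazolidin-2-one F8. The two diastereomers are separated by chromatography or crystallisation; F8 can be equilibrated with DBU and recycled. The route is rejoined at 11.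

**Further compounds**

F1 | step 9 | methyl 4-hydroxy-3-[(2R)-1-hydroxy-3-(4-hydroxy-3-methoxyphenyl)-3-methoxypropan-2-yl]-5-methoxybenzoate (both epimers at the methoxy-bearing carbon) | COC(=O)c1cc(OC)c(O)c(c1)[C@H](CO)C(OC)c1ccc(O)c(OC)c1
F2 | step 18 | (2S,3R)-7-methoxy-2-{3-methoxy-4-[(triisopropylsilyl)oxy]phenyl}-3-{[(triisopropylsilyl)oxy]methyl}-2,3-dihydro-1-benzofuran-5-carbaldehyde | O=Cc1cc(OC)c2c(c1)[C@H](CO[Si](C(C)C)(C(C)C)C(C)C)[C@@H](c1ccc(O[Si](C(C)C)(C(C)C)C(C)C)c(OC)c1)O2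
F3 | step 18 | (3S,4R)-3-{hydroxy[(2S,3R)-7-methoxy-2-{3-methoxy-4-[(triisopropylsilyl)oxy]phenyl}-3-{[(triisopropylsilyl)oxy]methyl}-2,3-dihydro-1-benzofuran-5-yl]methyl}-4-({3-methoxy-4-[(triisopropylsilyl)oxy]phenyl}methyl)oxolan-2-one (carbinol epimers) | COc1cc(C[C@H]2COC(=O)[C@@H]2C(O)c2cc(OC)c3c(c2)[C@H](CO[Si](C(C)C)(C(C)C)C(C)C)[C@@H](c2ccc(O[Si](C(C)C)(C(C)C)C(C)C)c(OC)c2)O3)ccc1O[Si](C(C)C)(C(C)C)C(C)C
F4 | step 6 | lithium enolate of tert-butyl ester 3 | [Li+].[O-]C(OC(C)(C)C)=Cc1cc(C(=O)OC)cc(OC)c1OCc1ccccc1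
F5 | step 6 | racemic tert-butyl 2-[2-(benzyloxy)-3-methoxy-5-(methoxycarbonyl)phenyl]-3-[4-(benzyloxy)-3-methoxyphenyl]propanoate | COC(=O)c1cc(OC)c(OCc2ccccc2)c(c1)C(C(=O)OC(C)(C)C)Cc1ccc(OCc2ccccc2)c(OC)c1
F6 | step 6 | racemic 2-[2-(benzyloxy)-3-methoxy-5-(methoxycarbonyl)phenyl]-3-[4-(benzyloxy)-3-methoxyphenyl]propanoic acid | COC(=O)c1cc(OC)c(OCc2ccccc2)c(c1)C(C(=O)O)Cc1ccc(OCc2ccccc2)c(OC)c1
F7 | step 6 | racemic mixed anhydride of acid F6 with pivalic acid | COC(=O)c1cc(OC)c(OCc2ccccc2)c(c1)C(C(=O)OC(=O)C(C)(C)C)Cc1ccc(OCc2ccccc2)c(OC)c1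
F8 | step 6 | (4R)-4-benzyl-3-{(2S)-2-[2-(benzyloxy)-3-methoxy-5-(methoxycarbonyl)phenyl]-3-[4-(benzyloxy)-3-methoxyphenyl]propanoyl}-1,3-oxazolidin-2-one | COC(=O)c1cc(OC)c(OCc2ccccc2)c(c1)[C@@H](C(=O)N1[C@H](Cc2ccccc2)COC1=O)Cc1ccc(OCc2ccccc2)c(OC)c1
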